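**Plan**

1. Numbering: the unprimed tetralone is C1(=O)–C2–C3–C4(OH)–C4a…C8a with C5–OH and C7–CH3; the primed tetralone is C1′(=O)…C4′(OH), with C7′ bonded to C3 and C8′–OH.
2. Retrosynthetic cuts, in order: the two phenol benzyl ethers and the C4′ silyl ether; then C4–C4a, which opens the cyclohexanone ring of the unprimed unit to a keto aldehyde with boron on C4a; then C2–C3, which gives a C7′ arylacetaldehyde and a bromoacetyl arylboronate.
3. Enabling feature: C4 is a benzylic carbinol bonded to arene carbon C4a, which lies between C5–O and the acyl-bearing C8a, so a C4a–metal bond can close only onto a C4 aldehyde. C3 is α to that aldehyde and carries aryl B, so it can epimerise before closure.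
4. Forward order: the primed bicycle comes from 4-chloro-3-methylphenol and maleic anhydride (naphthoquinone, dihydrodione, carbinol), and its C7′ side chain from O-allylation, Claisen rearrangement and alkene cleavage. Arene A comes from 4-methylcatechol (ortho-lithiation/acetylation, OTf to Bpin, α-bromination). Enamine alkylation joins the halves, the Rh step closes the last ring, and deprotection follows.
5. Stereochemistry: C4′ (R) from Noyori transfer hydrogenation; C4 (S) from the chiral Rh catalyst; C3 (R) by dynamic kinetic resolution of the aldehyde epimers in the same step, giving the cis product.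

Key step: step 16

Assumption: in step 16 the ligand antipode meant is the one that delivers the aryl group to the Re face of the formyl group (C4 S), to be settled on a model aldehyde.

**Route**

Step 1
Reactants: 1 4-chloro-3-methylphenol; 2 maleic anhydride
Product: 3 8-chloro-5-hydroxy-7-methylnaphthalene-1,4-dione
Conditions: AlCl3/NaCl melt, 180 °C; then ice/aq HCl
Reagents that add atoms: none
Why: Double Friedel–Crafts acylation of the phenol by the anhydride should build the quinone ring across C5–C6 of the phenol, because the chlorine blocks the position para to OH.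

Step 2
Reactants: 3 8-chloro-5-hydroxy-7-methylnaphthalene-1,4-dione
Product: 5 5-hydroxy-7-methyl-2,3-dihydronaphthalene-1,4-dione, via triol 4 (not isolated)
Conditions: SnCl2·2H2O, 4 M HCl, THF, 60 °C, Ar; then TFA, CH2Cl2, rt
Reagents that add atoms: none
Why: Sn(II) reduces the quinone and removes the peri chlorine (reductive dehalogenation through the keto tautomer of the chlorohydroquinone), and acid should then ketonise the 1,4,5-triol to the diketo tautomer held by the C5–OH···O=C4 hydrogen bond (hydroquinone–diketone tautomerisation).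

Step 3
Reactants: 5 5-hydroxy-7-methyl-2,3-dihydronaphthalene-1,4-dione
Product: 6 (4R)-4,8-dihydroxy-6-methyl-3,4-dihydronaphthalen-1(2H)-one
Conditions: RuCl[(R,R)-TsDPEN](p-cymene) (1 mol %), HCO2H/Et3N (5:2), EtOAc, 30 °C
Reagents that add atoms: none
Why: Noyori asymmetric transfer hydrogenation should reduce the free aryl ketone and spare the chelated, phenol-conjugated one, the (R,R) catalyst giving the R carbinol as it does with 1-tetralone.

Step 4
Reactants: 6 (4R)-4,8-dihydroxy-6-methyl-3,4-dihydronaphthalen-1(2H)-one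
Product: 7 (4R)-4-hydroxy-6-methyl-8-(prop-2-en-1-yloxy)-3,4-dihydronaphthalen-1(2H)-one
Conditions: allyl bromide, K2CO3, acetone, reflux
Reagents that add atoms: allyl bromide, C=CCBr
Why: Williamson etherification takes place at the phenol only, since carbonate does not deprotonate the secondary alcohol.

Step 5
Reactants: 7 (4R)-4-hydroxy-6-methyl-8-(prop-2-en-1-yloxy)-3,4-dihydronaphthalen-1(2H)-one
Product: 8 (4R)-4-[(tert-butyldimethylsilyl)oxy]-6-methyl-8-(prop-2-en-1-yloxy)-3,4-dihydronaphthalen-1(2H)-one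
Conditions: TBSCl, imidazole, DMF, rt
Reagents that add atoms: tert-butyldimethylsilyl chloride, CC(C)(C)[Si](C)(C)Cl
Why: Imidazole-mediated silylation protects the benzylic carbinol so that it withstands the thermal step that follows.

Step 6
Reactants: 8 (4R)-4-[(tert-butyldimethylsilyl)oxy]-6-methyl-8-(prop-2-en-1-yloxy)-3,4-dihydronaphthalen-1(2H)-one
Product: 9 (4R)-4-[(tert-butyldimethylsilyl)oxy]-8-hydroxy-6-methyl-7-(prop-2-en-1-yl)-3,4-dihydronaphthalen-1(2H)-one
Conditions: PhNEt2, 190 °C, sealed tube, Ar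
Reagents that add atoms: none
Why: The aromatic Claisen rearrangement can deliver the allyl group only to C7′, the single free ortho position, and tautomerisation restores the chelated phenol without touching C4′.

Step 7
Reactants: 9 (4R)-4-[(tert-butyldimethylsilyl)oxy]-8-hydroxy-6-methyl-7-(prop-2-en-1-yl)-3,4-dihydronaphthalen-1(2H)-one
Product: 10 (4R)-8-(benzyloxy)-4-[(tert-butyldimethylsilyl)oxy]-6-methyl-7-(prop-2-en-1-yl)-3,4-dihydronaphthalen-1(2H)-one
Conditions: BnBr, K2CO3, Bu4NI (cat.), DMF, 60 °C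
Reagents that add atoms: benzyl bromide, BrCc1ccccc1
Why: Williamson benzylation of the hindered phenol prevents lactol formation with the aldehyde made next and gives an ether that is removable under neutral conditions.

Step 8
Reactants: 10 (4R)-8-(benzyloxy)-4-[(tert-butyldimethylsilyl)oxy]-6-methyl-7-(prop-2-en-1-yl)-3,4-dihydronaphthalen-1(2H)-one
Product: 11 2-[(5R)-1-(benzyloxy)-5-[(tert-butyldimethylsilyl)oxy]-3-methyl-8-oxo-5,6,7,8-tetrahydronaphthalen-2-yl]acetaldehyde
Conditions: OsO4 (2 mol %), NaIO4, 2,6-lutidine, dioxane/H2O, rt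
Reagents that add atoms: sodium periodate, [Na+].[O-]I(=O)(=O)=O (terminal oxidant and oxygen source, relayed by catalytic osmium tetroxide, O=[Os](=O)(=O)=O)
Why: Lemieux–Johnson cleavage of the terminal alkene should give the arylacetaldehyde directly, with lutidine suppressing over-oxidation.

Step 9
Reactants: 12 4-methylbenzene-1,2-diol
Product: 13 1,2-bis(methoxymethoxy)-4-methylbenzene
Conditions: MOMCl, i-Pr2NEt, CH2Cl2, 0 °C to rt
Reagents that add atoms: chloromethyl methyl ether, COCCl
Why: Acetal-type O-alkylation of both phenols installs the directing groups for ortho-metalation.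

Step 10
Reactants: 13 1,2-bis(methoxymethoxy)-4-methylbenzene
Product: 16 1-(2,3-dihydroxy-5-methylphenyl)ethan-1-one, via aryllithium 14 (not isolated), via bis-MOM ketone 15 (not isolated)
Conditions: n-BuLi, TMEDA, THF, 0 °C; then MeC(O)N(OMe)Me, −78 °C to rt; then 3 M HCl, MeOH, 50 °C
Reagents that add atoms: N-methoxy-N-methylacetamide, CC(=O)N(C)OC
Why: Directed ortho-metalation should occur at the OMOM-flanked position remote from the methyl group, Weinreb amide acylation stops at the ketone, and methanolic acid then removes both acetals.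

Step 11
Reactants: 16 1-(2,3-dihydroxy-5-methylphenyl)ethan-1-one
Product: 17 1-[3-(benzyloxy)-2-hydroxy-5-methylphenyl]ethan-1-one
Conditions: NaH (2.1 equiv), DMSO/THF, rt, Ar; BnBr (1.0 equiv)
Reagents that add atoms: benzyl bromide, BrCc1ccccc1
Why: In the dianion the C3 phenoxide, which is not conjugated to the acetyl group, is the more nucleophilic, so Williamson alkylation should be regioselective there.

Step 12
Reactants: 17 1-[3-(benzyloxy)-2-hydroxy-5-methylphenyl]ethan-1-one
Product: 18 2-acetyl-6-(benzyloxy)-4-methylphenyl trifluoromethanesulfonate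
Conditions: Tf2O, pyridine, CH2Cl2, 0 °C
Reagents that add atoms: trifluoromethanesulfonic anhydride, O=S(=O)(OS(=O)(=O)C(F)(F)F)C(F)(F)F
Why: O-sulfonylation turns the chelated phenol into the leaving group that marks the future C4a.

Step 13
Reactants: 18 2-acetyl-6-(benzyloxy)-4-methylphenyl trifluoromethanesulfonate
Product: 19 1-[3-(benzyloxy)-5-methyl-2-(4,4,5,5-tetramethyl-1,3,2-dioxaborolan-2-yl)phenyl]ethan-1-one
Conditions: B2pin2, PdCl2(dppf) (5 mol %), KOAc, dioxane, 90 °C
Reagents that add atoms: bis(pinacolato)diboron, CC1(C)OB(OC1(C)C)B1OC(C)(C)C(C)(C)O1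
Why: Miyaura borylation of the aryl triflate is helped by the ortho acetyl group in oxidative addition, and acetate is too weak a base to enolise the ketone or promote Suzuki coupling.

Step 14
Reactants: 19 1-[3-(benzyloxy)-5-methyl-2-(4,4,5,5-tetramethyl-1,3,2-dioxaborolan-2-yl)phenyl]ethan-1-one
Product: 21 1-[3-(benzyloxy)-5-methyl-2-(4,4,5,5-tetramethyl-1,3,2-dioxaborolan-2-yl)phenyl]-2-bromoethan-1-one, via silyl enol ether 20 (not isolated)
Conditions: TMSOTf, Et3N, CH2Cl2, 0 °C; then NBS, THF, −78 to 0 °C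
Reagents that add atoms: N-bromosuccinimide, O=C1CCC(=O)N1Br
Why: Bromination of the preformed silyl enol ether is specific for the acetyl carbon and avoids both ring bromination and acid.

Step 15
Reactants: 11 2-[(5R)-1-(benzyloxy)-5-[(tert-butyldimethylsilyl)oxy]-3-methyl-8-oxo-5,6,7,8-tetrahydronaphthalen-2-yl]acetaldehyde; 21 1-[3-(benzyloxy)-5-methyl-2-(4,4,5,5-tetramethyl-1,3,2-dioxaborolan-2-yl)phenyl]-2-bromoethan-1-one
Product: 24 4-[3-(benzyloxy)-5-methyl-2-(4,4,5,5-tetramethyl-1,3,2-dioxaborolan-2-yl)phenyl]-2-[(5R)-1-(benzyloxy)-5-[(tert-butyldimethylsilyl)oxy]-3-methyl-8-oxo-5,6,7,8-tetrahydronaphthalen-2-yl]-4-oxobutanal (both epimers at the formyl-bearing carbon, the future C3), via enamine 22 (not isolated), via iminium bromide 23 (not isolated)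
Conditions: pyrrolidine, 4 Å MS, PhMe, rt; evaporate; then 21, MeCN, 0 °C to rt; then AcOH/NaOAc buffer (pH 5), rt
Reagents that add atoms: none
Why: In a Stork enamine alkylation the β-carbon of the aldehyde enamine displaces the primary phenacyl bromide to form C2–C3, and buffered hydrolysis returns the aldehyde; C3 forms without control, which is intended.

Step 16
Reactants: 24 4-[3-(benzyloxy)-5-methyl-2-(4,4,5,5-tetramethyl-1,3,2-dioxaborolan-2-yl)phenyl]-2-[(5R)-1-(benzyloxy)-5-[(tert-butyldimethylsilyl)oxy]-3-methyl-8-oxo-5,6,7,8-tetrahydronaphthalen-2-yl]-4-oxobutanal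
Product: 25 (3R,4S)-5-(benzyloxy)-3-[(5R)-1-(benzyloxy)-5-[(tert-butyldimethylsilyl)oxy]-3-methyl-8-oxo-5,6,7,8-tetrahydronaphthalen-2-yl]-4-hydroxy-7-methyl-3,4-dihydronaphthalen-1(2H)-one
Conditions: [Rh(C2H4)2Cl]2 (2.5 mol %), chiral diene ligand (e.g. Ph-bod*, 6 mol %, as the antipode that gives the (4S) product), K3PO4 (aq), dioxane/H2O (10:1), 40 °C, degassed
Reagents that add atoms: none
Why: Proposed new method: base-assisted B-to-Rh transmetalation places rhodium on C4a, the aryl–Rh bond adds across the tethered formyl group through a four-centre transition state, and water cleaves the C4 rhodium alkoxide and returns Rh–OH. The closest known reaction type is the Rh(I)-catalysed enantioselective 1,2-addition of arylboron reagents to aldehydes and, intramolecularly, to ketones; its coupling to in situ racemisation of an α-aryl aldehyde is the untested part, reasoned from the ease with which such aldehydes enolise in mild aqueous base. The cyclohexanone ring of the unprimed tetralone closes in the 6-exo-trig mode by C4a attacking the exocyclic C=O. C4 (S) is set by the ligand, which should deliver the aryl group to the Re face, and C3 (R) by dynamic kinetic resolution: only in the 3R epimer can aryl B lie pseudo-equatorial and anti to the incoming C4a (Felkin–Anh) while the carbonyl oxygen sits pseudo-axial toward rhodium, which is the cis arrangement, and the slower 3S epimer is fed back through the enol. The step needs chemoselectivity for the aldehyde over two aryl ketones and a single site of closure: the A ketone is ortho to the C–Rh bond and out of reach, the B ketone is remote and less electrophilic, and the boron lies between C5–O and C8a so that only C4a can bond.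

Step 17
Reactants: 25 (3R,4S)-5-(benzyloxy)-3-[(5R)-1-(benzyloxy)-5-[(tert-butyldimethylsilyl)oxy]-3-methyl-8-oxo-5,6,7,8-tetrahydronaphthalen-2-yl]-4-hydroxy-7-methyl-3,4-dihydronaphthalen-1(2H)-one
Product: 26 (3R,4S)-5-(benzyloxy)-3-[(5R)-1-(benzyloxy)-5-hydroxy-3-methyl-8-oxo-5,6,7,8-tetrahydronaphthalen-2-yl]-4-hydroxy-7-methyl-3,4-dihydronaphthalen-1(2H)-one
Conditions: HF·pyridine, pyridine, THF, 0 °C to rt
Reagents that add atoms: none
Why: Buffered fluoride cleavage of the silyl ether avoids the acid that could ionise the ortho-alkoxybenzylic C4 carbinol.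

Step 18
Reactants: 26 (3R,4S)-5-(benzyloxy)-3-[(5R)-1-(benzyloxy)-5-hydroxy-3-methyl-8-oxo-5,6,7,8-tetrahydronaphthalen-2-yl]-4-hydroxy-7-methyl-3,4-dihydronaphthalen-1(2H)-one
Product: 27 (3R,4S)-3-[(5R)-1,5-dihydroxy-3-methyl-8-oxo-5,6,7,8-tetrahydronaphthalen-2-yl]-4,5-dihydroxy-7-methyl-3,4-dihydronaphthalen-1(2H)-one
Conditions: H2 (1 atm), 10% Pd/C, EtOAc, rt, stopped at full conversion
Reagents that add atoms: none
Why: Hydrogenolysis of the two aryl benzyl ethers under neutral conditions should be much faster than cleavage of the benzylic C–OH bonds or reduction of the aryl ketones, and no stereocentre is touched.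

**Compound list**

1 | 4-chloro-3-methylphenol | Cc1cc(O)ccc1Cl | starting material
2 | maleic anhydride | O=C1OC(=O)C=C1 | starting material
3 | 8-chloro-5-hydroxy-7-methylnaphthalene-1,4-dione | Cc1cc(O)c2C(=O)C=CC(=O)c2c1Cl | intermediate
4 | 7-methylnaphthalene-1,4,5-triol (formed in situ) | Cc1cc(O)c2c(O)ccc(O)c2c1 | intermediate
5 | 5-hydroxy-7-methyl-2,3-dihydronaphthalene-1,4-dione | Cc1cc(O)c2C(=O)CCC(=O)c2c1 | intermediate
6 | (4R)-4,8-dihydroxy-6-methyl-3,4-dihydronaphthalen-1(2H)-one | Cc1cc2c(c(O)c1)C(=O)CC[C@H]2O | intermediate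
7 | (4R)-4-hydroxy-6-methyl-8-(prop-2-en-1-yloxy)-3,4-dihydronaphthalen-1(2H)-one | Cc1cc2c(c(OCC=C)c1)C(=O)CC[C@H]2O | intermediate
8 | (4R)-4-[(tert-butyldimethylsilyl)oxy]-6-methyl-8-(prop-2-en-1-yloxy)-3,4-dihydronaphthalen-1(2H)-one | Cc1cc2c(c(OCC=C)c1)C(=O)CC[C@H]2O[Si](C)(C)C(C)(C)C | intermediate
9 | (4R)-4-[(tert-butyldimethylsilyl)oxy]-8-hydroxy-6-methyl-7-(prop-2-en-1-yl)-3,4-dihydronaphthalen-1(2H)-one | Cc1cc2c(c(O)c1CC=C)C(=O)CC[C@H]2O[Si](C)(C)C(C)(C)C | intermediate
10 | (4R)-8-(benzyloxy)-4-[(tert-butyldimethylsilyl)oxy]-6-methyl-7-(prop-2-en-1-yl)-3,4-dihydronaphthalen-1(2H)-one | Cc1cc2c(c(OCc3ccccc3)c1CC=C)C(=O)CC[C@H]2O[Si](C)(C)C(C)(C)C | intermediate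
11 | 2-[(5R)-1-(benzyloxy)-5-[(tert-butyldimethylsilyl)oxy]-3-methyl-8-oxo-5,6,7,8-tetrahydronaphthalen-2-yl]acetaldehyde | Cc1cc2c(c(OCc3ccccc3)c1CC=O)C(=O)CC[C@H]2O[Si](C)(C)C(C)(C)C | intermediate
12 | 4-methylbenzene-1,2-diol (4-methylcatechol) | Cc1ccc(O)c(O)c1 | starting material
13 | 1,2-bis(methoxymethoxy)-4-methylbenzene | COCOc1ccc(C)cc1OCOC | intermediate
14 | [2,3-bis(methoxymethoxy)-5-methylphenyl]lithium (formed in situ) | [Li]c1cc(C)cc(OCOC)c1OCOC | intermediate
15 | 1-[2,3-bis(methoxymethoxy)-5-methylphenyl]ethan-1-one (formed in situ) | CC(=O)c1cc(C)cc(OCOC)c1OCOC | intermediate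
16 | 1-(2,3-dihydroxy-5-methylphenyl)ethan-1-one | CC(=O)c1cc(C)cc(O)c1O | intermediate
17 | 1-[3-(benzyloxy)-2-hydroxy-5-methylphenyl]ethan-1-one | CC(=O)c1cc(C)cc(OCc2ccccc2)c1O | intermediate
18 | 2-acetyl-6-(benzyloxy)-4-methylphenyl trifluoromethanesulfonate | CC(=O)c1cc(C)cc(OCc2ccccc2)c1OS(=O)(=O)C(F)(F)F | intermediate
19 | 1-[3-(benzyloxy)-5-methyl-2-(4,4,5,5-tetramethyl-1,3,2-dioxaborolan-2-yl)phenyl]ethan-1-one | CC(=O)c1cc(C)cc(OCc2ccccc2)c1B3OC(C)(C)C(C)(C)O3 | intermediate
20 | trimethylsilyl enol ether of 19 (formed in situ) | C=C(O[Si](C)(C)C)c1cc(C)cc(OCc2ccccc2)c1B3OC(C)(C)C(C)(C)O3 | intermediate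
21 | 1-[3-(benzyloxy)-5-methyl-2-(4,4,5,5-tetramethyl-1,3,2-dioxaborolan-2-yl)phenyl]-2-bromoethan-1-one | BrCC(=O)c1cc(C)cc(OCc2ccccc2)c1B3OC(C)(C)C(C)(C)O3 | intermediate
22 | (E)-pyrrolidine enamine of aldehyde 11 (formed in situ) | Cc1cc2c(c(OCc3ccccc3)c1/C=C/N4CCCC4)C(=O)CC[C@H]2O[Si](C)(C)C(C)(C)C | intermediate
23 | C-alkylated pyrrolidinium (iminium) bromide, both C3 epimers (formed in situ) | Cc1cc(OCc2ccccc2)c(B2OC(C)(C)C(C)(C)O2)c(c1)C(=O)CC(C=[N+]5CCCC5)c1c(C)cc2c(c1OCc3ccccc3)C(=O)CC[C@H]2O[Si](C)(C)C(C)(C)C.[Br-] | intermediate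
24 | 4-[3-(benzyloxy)-5-methyl-2-(4,4,5,5-tetramethyl-1,3,2-dioxaborolan-2-yl)phenyl]-2-[(5R)-1-(benzyloxy)-5-[(tert-butyldimethylsilyl)oxy]-3-methyl-8-oxo-5,6,7,8-tetrahydronaphthalen-2-yl]-4-oxobutanal, both epimers at C2 of the butanal | Cc1cc(OCc2ccccc2)c(B2OC(C)(C)C(C)(C)O2)c(c1)C(=O)CC(C=O)c1c(C)cc2c(c1OCc3ccccc3)C(=O)CC[C@H]2O[Si](C)(C)C(C)(C)C | intermediate
25 | (3R,4S)-5-(benzyloxy)-3-[(5R)-1-(benzyloxy)-5-[(tert-butyldimethylsilyl)oxy]-3-methyl-8-oxo-5,6,7,8-tetrahydronaphthalen-2-yl]-4-hydroxy-7-methyl-3,4-dihydronaphthalen-1(2H)-one | Cc1cc(OCc2ccccc2)c2c(c1)C(=O)C[C@H](c1c(C)cc3c(c1OCc4ccccc4)C(=O)CC[C@H]3O[Si](C)(C)C(C)(C)C)[C@@H]2O | intermediate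
26 | (3R,4S)-5-(benzyloxy)-3-[(5R)-1-(benzyloxy)-5-hydroxy-3-methyl-8-oxo-5,6,7,8-tetrahydronaphthalen-2-yl]-4-hydroxy-7-methyl-3,4-dihydronaphthalen-1(2H)-one | Cc1cc(OCc2ccccc2)c2c(c1)C(=O)C[C@H](c1c(C)cc3c(c1OCc4ccccc4)C(=O)CC[C@H]3O)[C@@H]2O | intermediate
27 | (3R,4S)-3-[(5R)-1,5-dihydroxy-3-methyl-8-oxo-5,6,7,8-tetrahydronaphthalen-2-yl]-4,5-dihydroxy-7-methyl-3,4-dihydronaphthalen-1(2H)-one (CNP0228272.3) | Cc1cc(O)c2c(c1)C(=O)C[C@H](c1c(C)cc3c(c1O)C(=O)CC[C@H]3O)[C@@H]2O | target

**Step count and risks**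

Total: 18 steps. Longest linear sequence: 12 steps (steps 1–8 and 15–18, from 4-chloro-3-methylphenol); the arene A branch (steps 9–14) has 6 steps before the union.

Step 16 (Proposed new method). Ring closure may outrun epimerisation at C3, or the catalyst may not discriminate enough between the two aldehyde epimers, so that C3/C4 diastereomers accumulate. Transmetalation of the boronate, which has two ortho substituents, may also be slow enough for protodeboronation to compete. The fallback uses known chemistry without boron or catalyst control. It sets out from triflate 18 (with enamine 22 from aldehyde 11) and rejoins the route at 25. Direct α-bromination of 18 with PhNMe3Br3 in THF would give 2-(benzyloxy)-6-(bromoacetyl)-4-methylphenyl trifluoromethanesulfonate F1. Alkylation of enamine 22 with it would give the corresponding C-alkylated iminium bromide F2 (not isolated), and buffered hydrolysis the triflate analogue of the keto aldehyde F3. A Nozaki–Hiyama–Kishi closure (CrCl2, cat. NiCl2, DMF, rt) would then form C4–C4a by addition of the aryl chromium species to the aldehyde. Under these neutral conditions C3 should not epimerise, and each epimer is expected to close through the same Felkin-type arrangement to a cis product: 25 from the 3R epimer and the (3S,4R) diastereomer of 25 F4 from the other. Because C4′ is already resolved these are diastereomers, to be separated by chromatography, and 25 continues with step 17.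

Step 15. N-alkylation, slow C-alkylation at an enamine carbon shielded by two ortho substituents, and self-condensation of the arylacetaldehyde may erode the union. The fallback sets out from 11 and 21 and returns at 24. It is a photoredox organocatalytic α-alkylation: pyrrolidine (20 mol %), Ru(bpy)3Cl2 (1 mol %), 2,6-lutidine, DMF and blue light. The phenacyl radical formed from 21 by single-electron reduction adds to the catalytic amount of enamine 22; oxidation of the α-amino radical gives iminium 23, whose hydrolysis releases 24 and the amine. A radical addition replaces the SN2 step and is less sensitive to crowding, and no compound outside the list is made.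

Step 3. Incomplete site selection between the two carbonyl groups, over-reduction, or reversion of the dione to the naphthalenetriol in the amine-containing medium may lower conversion or enantiomeric purity. The fallback sets out from 5 and returns at 6. NaBH4 (MeOH, −20 °C) should reduce only the non-chelated ketone and give racemic 4,8-dihydroxy-6-methyl-3,4-dihydronaphthalen-1(2H)-one F5. Lipase-catalysed kinetic resolution (Burkholderia cepacia lipase, vinyl acetate, MTBE, 30 °C) is expected to acylate the R carbinol, as with 1-tetralol, to give (4R)-4-acetoxy-8-hydroxy-6-methyl-3,4-dihydronaphthalen-1(2H)-one F6, which is separated from the unreacted S alcohol. Methanolysis (K2CO3, MeOH, 0 °C) then returns 6.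

**Further compounds**

F1 | step 16 | 2-(benzyloxy)-6-(bromoacetyl)-4-methylphenyl trifluoromethanesulfonate | O=C(CBr)c1cc(C)cc(OCc2ccccc2)c1OS(=O)(=O)C(F)(F)F
F2 | step 16 | C-alkylated pyrrolidinium (iminium) bromide of the triflate series, both C3 epimers (not isolated) | Cc1cc(OCc2ccccc2)c(OS(=O)(=O)C(F)(F)F)c(c1)C(=O)CC(C=[N+]5CCCC5)c1c(C)cc2c(c1OCc3ccccc3)C(=O)CC[C@H]2O[Si](C)(C)C(C)(C)C.[Br-]
F3 | step 16 | 2-(benzyloxy)-4-methyl-6-{3-[(5R)-1-(benzyloxy)-5-[(tert-butyldimethylsilyl)oxy]-3-methyl-8-oxo-5,6,7,8-tetrahydronaphthalen-2-yl]-4-oxobutanoyl}phenyl trifluoromethanesulfonate, both C3 epimers | Cc1cc(OCc2ccccc2)c(OS(=O)(=O)C(F)(F)F)c(c1)C(=O)CC(C=O)c1c(C)cc2c(c1OCc3ccccc3)C(=O)CC[C@H]2O[Si](C)(C)C(C)(C)C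
F4 | step 16 | (3S,4R)-5-(benzyloxy)-3-[(5R)-1-(benzyloxy)-5-[(tert-butyldimethylsilyl)oxy]-3-methyl-8-oxo-5,6,7,8-tetrahydronaphthalen-2-yl]-4-hydroxy-7-methyl-3,4-dihydronaphthalen-1(2H)-one | Cc1cc(OCc2ccccc2)c2c(c1)C(=O)C[C@@H](c1c(C)cc3c(c1OCc4ccccc4)C(=O)CC[C@H]3O[Si](C)(C)C(C)(C)C)[C@H]2O
F0 | step 15 | none | none
F5 | step 3 | rac-4,8-dihydroxy-6-methyl-3,4-dihydronaphthalen-1(2H)-one | Cc1cc2c(c(O)c1)C(=O)CCC2O
F6 | step 3 | (4R)-4-acetoxy-8-hydroxy-6-methyl-3,4-dihydronaphthalen-1(2H)-one | Cc1cc2c(c(O)c1)C(=O)CC[C@H]2OC(C)=O
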